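## Retrosynthetic overview

1. The target (S)-diheteroarylmethine comes from bis-Boc bis-amide **12**, which comes from diamine **10**. **10** comes from bis-phthalimide **9**. The two dibromopyrrole amides are installed at the end from a trichloroacetylpyrrole.
2. **9** comes from a Suzuki coupling of the hindered bromide **8** with (E)-alkenyl-Bpin **6**, which sets the E-alkene.
3. **8** is made by the key new step: chiral-acid hydroarylation of the alkenylimidazole **7** (protonated to an azafulvenium) by C5–H of 4-bromo-2-(Boc-amino)imidazole **4**. This forms the C–C bond and sets the (S)-centre.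
4. **7** comes from **4** and **6** by Suzuki coupling. **4** comes from 2-aminoimidazole by Boc protection, dibromination and mono-debromination. **6** comes from hydroboration of N-propargylphthalimide.
5. No heterocycle is constructed. Both 2-aminoimidazoles come from commercial 2-aminoimidazole, and the pyrrole comes pre-brominated as its trichloroketone.

Assumptions:
- NH tautomers are drawn as in the target.
- Boc2O in MeOH gives the exocyclic NHBoc as the thermodynamic product, because any ring N-Boc is methanolysed.
- The target stereocentre is (S) by CIP (Im-B > Im-A > CH2 > H). The catalyst antipode giving (S) would be established by screening both.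

## Route

**Step 1**
Reactants: **1** 2-amino-1H-imidazole (as hemisulfate)
Product: **2** tert-butyl (1H-imidazol-2-yl)carbamate
Conditions: Boc2O (1.05 equiv), Et3N (2.5 equiv), MeOH, 25 → 50 °C
Reagents that add atoms: Boc2O, CC(C)(C)OC(=O)OC(=O)OC(C)(C)C
Why: Chemoselective carbamoylation of the exocyclic amine, since any ring N-Boc is cleaved by MeOH. The Boc group lowers the basicity of the aminoimidazole, which is needed later for Brønsted-acid catalysis.

**Step 2**
Reactants: **2**
Product: **3** tert-butyl (4,5-dibromo-1H-imidazol-2-yl)carbamate
Conditions: NBS (2.1 equiv), THF, 0 °C → 25 °C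
Reagents that add atoms: NBS, O=C1CCC(=O)N1Br
Why: Electrophilic bromination at both free carbons of the electron-rich 2-acylaminoimidazole.

**Step 3**
Reactants: **3**
Product: **4** tert-butyl (4-bromo-1H-imidazol-2-yl)carbamate
Conditions: Na2SO3 (10 equiv), dioxane/H2O 1:1, 95 °C, 24 h
Reagents that add atoms: none (Br is replaced by H from the solvent)
Why: Sulfite reductive mono-debromination, as in the standard 4,5-dibromoimidazole → 4-bromoimidazole conversion. Once one bromine is removed the ring is too electron-rich for a second reduction, so the reaction stops at the mono-bromide.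

**Step 4**
Reactants: **5** N-propargylphthalimide; HBpin
Product: **6** 2-[(E)-3-(Bpin)allyl]isoindoline-1,3-dione
Conditions: HBpin (1.2 equiv), Cp2Zr(H)Cl (10 mol%), neat, 60 °C
Reagents that add atoms: HBpin, [H]B1OC(C)(C)C(C)(C)O1
Why: Zr-catalysed syn-hydroboration of a terminal alkyne gives the terminal (E)-alkenylboronate.

**Step 5**
Reactants: **4**; **6**
Product: **7** tert-butyl {4-[(E)-3-phthalimidoprop-1-en-1-yl]-1H-imidazol-2-yl}carbamate
Conditions: **6** (1.3 equiv), XPhos Pd G2 (3 mol%), K3PO4 (3 equiv), dioxane/H2O 10:1, 80 °C, 3 h
Reagents that add atoms: none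
Why: Suzuki–Miyaura coupling of an NH-free 4-bromoimidazole with an alkenyl-Bpin, which retains the E geometry. Phthalimide is chosen as a non-nucleophilic nitrogen group; an NHBoc would trap the cation in step 6 as a cyclic carbamate.

**Step 6 (key step)**
Reactants: **7** (electrophile, 1.0 equiv, syringe-pump addition); **4** (nucleophile, 4.0 equiv)
Product: **8** tert-butyl {4-bromo-5-[(S)-1-(2-(Boc-amino)-1H-imidazol-4-yl)-3-phthalimidopropyl]-1H-imidazol-2-yl}carbamate
Conditions: IDPi (BINOL-derived imidodiphosphorimidate, 5 mol%; the enantiomer that delivers the (S)-methine), PhCF3/CH2Cl2 4:1, –10 → 25 °C, 48 h; **7** added over 10 h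
Reagents that add atoms: none (atom-economical hydroarylation)
Why: Proposed new method: the strong confined Brønsted acid protonates the C=C of **7** at the carbon remote from the ring. This gives a benzylic-type 4-alkylidene-imidazolium (azafulvenium), whose NH and carbamate NH hydrogen-bond to the chiral anion. C5–H of **4** is the only free ring carbon and is enamine-like, so it attacks one enantiotopic face of the cation inside the chiral pocket. Loss of H+ rearomatises the ring and regenerates the catalyst, setting the (S) diheteroarylmethine centre. The closest known chemistry is IDPi/CPA-catalysed enantioselective hydroarylation of styrenes and vinylindoles, and CPA Friedel–Crafts alkylation of indoles via indolylmethanol-derived vinylogous iminium ions. This proposal extends that reactivity to alkenylimidazoles and imidazole C–H nucleophiles. The 4-fold excess of **4** and slow addition of **7** suppress self-coupling of **7**, and the bromine blocks C4 of the nucleophile so the regiochemistry is unambiguous.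

**Step 7**
Reactants: **8**; **6**
Product: **9** bis-phthalimide, 4-[(E)-3-phthalimidopropenyl] on imidazole B (Br replaced)
Conditions: **6** (2.0 equiv), XPhos Pd G3 (5 mol%), K3PO4 (3 equiv), dioxane/H2O 10:1, 90 °C, 4 h
Reagents that add atoms: none
Why: Suzuki coupling installs the second E-alkenyl chain. The stereocentre is a non-acidic diheteroaryl methine and is untouched.

**Step 8**
Reactants: **9**
Product: **10** diamine, tert-butyl N-protected at both imidazoles, with free CH2CH2NH2 and (E)-CH=CH–CH2NH2 chains
Conditions: 33% MeNH2 in EtOH, 25 °C, 12 h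
Reagents that add atoms: none (the phthalamide by-product is discarded)
Why: Ing–Manske-type aminolysis removes both phthalimides. The Boc groups, the alkene and the stereocentre are unaffected.

**Step 9**
Reactants: **10**; **11** 4,5-dibromo-2-(trichloroacetyl)-1H-pyrrole (2.5 equiv)
Product: **12** bis-Boc bis(dibromopyrrole carboxamide)
Conditions: Et3N (3 equiv), DMF, 25 °C, 16 h
Reagents that add atoms: none (**11** is the reactant; CHCl3 is lost)
Why: Haloform-type acyl transfer from the trichloroketone to the two primary amines only. The Boc-protected 2-aminoimidazoles and the imidazole NHs are unreactive, and this is the standard oroidin-type amide formation.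

**Step 10**
Reactants: **12**
Product: **13** target
Conditions: 4 M HCl/dioxane, CH2Cl2, anisole (5 equiv), 0 → 25 °C, 3 h; neutralise with aq. NaHCO3 or SCX, then prep-HPLC
Reagents that add atoms: none (the free base is isolated)
Why: Acidolytic removal of both Boc groups. The resulting aminoimidazolium rings are deactivated, so there is no retro-Friedel–Crafts ionisation or racemisation, and the dibromopyrrole amides and E-alkene survive.

## Compound list

| # | Name | SMILES | Role |
|---|---|---|---|
| 1 | 2-Amino-1H-imidazole (hemisulfate) | Nc1ncc[nH]1 | starting material |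
| 2 | tert-Butyl (1H-imidazol-2-yl)carbamate | CC(C)(C)OC(=O)Nc1ncc[nH]1 | intermediate |
| 3 | tert-Butyl (4,5-dibromo-1H-imidazol-2-yl)carbamate | CC(C)(C)OC(=O)Nc1nc(Br)c(Br)[nH]1 | intermediate |
| 4 | tert-Butyl (4-bromo-1H-imidazol-2-yl)carbamate | CC(C)(C)OC(=O)Nc1nc(Br)c[nH]1 | intermediate |
| 5 | N-Propargylphthalimide | C#CCN1C(=O)c2ccccc2C1=O | starting material |
| 6 | (E)-3-phthalimidoprop-1-enyl-Bpin | O=C1c2ccccc2C(=O)N1C/C=C/B1OC(C)(C)C(C)(C)O1 | intermediate |
| 7 | Boc-aminoimidazolyl (E)-allylphthalimide | CC(C)(C)OC(=O)Nc1ncc(/C=C/CN2C(=O)c3ccccc3C2=O)[nH]1 | intermediate |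
| 8 | (S)-bromo diimidazolylpropyl phthalimide (bis-NHBoc) | CC(C)(C)OC(=O)Nc1ncc([C@H](CCN2C(=O)c3ccccc3C2=O)c2[nH]c(NC(=O)OC(C)(C)C)nc2Br)[nH]1 | intermediate |
| 9 | (S)-bis-phthalimide, bis-NHBoc | CC(C)(C)OC(=O)Nc1ncc([C@H](CCN2C(=O)c3ccccc3C2=O)c2[nH]c(NC(=O)OC(C)(C)C)nc2/C=C/CN2C(=O)c3ccccc3C2=O)[nH]1 | intermediate |
| 10 | (S)-diamine, bis-NHBoc | CC(C)(C)OC(=O)Nc1ncc([C@H](CCN)c2[nH]c(NC(=O)OC(C)(C)C)nc2/C=C/CN)[nH]1 | intermediate |
| 11 | 4,5-Dibromo-2-(trichloroacetyl)-1H-pyrrole | O=C(c1cc(Br)c(Br)[nH]1)C(Cl)(Cl)Cl | starting material |
| 12 | (S)-bis-Boc bis-amide | CC(C)(C)OC(=O)Nc1ncc([C@H](CCNC(=O)c2cc(Br)c(Br)[nH]2)c2[nH]c(NC(=O)OC(C)(C)C)nc2/C=C/CNC(=O)c2cc(Br)c(Br)[nH]2)[nH]1 | intermediate |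
| 13 | Target (S) | Nc1ncc([C@H](CCNC(=O)c2cc(Br)c(Br)[nH]2)c2[nH]c(N)nc2/C=C/CNC(=O)c2cc(Br)c(Br)[nH]2)[nH]1 | target |

## Step count

- Total steps: 10
- Longest linear sequence: 9 (steps 1, 2, 3, 5, 6, 7, 8, 9, 10)

## Three steps most likely to fail

1. **Step 6 (proposed new enantioselective hydroarylation).** Risks are poor C-protonation of the alkene, oligomerisation of **7**, and low ee. Fallback: make racemic **8** by achiral TfOH-promoted Friedel–Crafts hydroarylation of **7** with excess **4**, then separate the enantiomers by preparative chiral SFC or HPLC and carry (S)-**8** forward. This is known chemistry and changes the approach from catalytic asymmetric induction to resolution.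
2. **Step 7 (hindered Suzuki on 8, with Pd and aqueous base near phthalimide).** Fallback: use the 2-(Boc-amino)imidazole-4-carbaldehyde in place of **4** as the nucleophile in step 6. After the Friedel–Crafts step, build the E-allylamine chain by HWE olefination with triethyl phosphonoacetate, DIBAL reduction of the ester, then Mitsunobu with phthalimide. This is known chemistry with no Pd coupling at the hindered position.
3. **Step 3 (clean mono-debromination of Boc-protected 3 by sulfite).** The Boc group may not survive, or debromination may be incomplete. Fallback: treat **3** with i-PrMgCl·LiCl (3.5 equiv, THF, –20 °C) for Br/Mg exchange and quench with water. This replaces the reductive sulfite route with a metal–halogen exchange.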